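I had no rate constants for this flask, so I took its time scales from the south-east run, which is this same flask followed so far.

| flask | substrate | partner | initiator | remark | time |
|---|---|---|---|---|---|
| south-east | 0.10 M | 0.80 equiv | 11 mol% | the very flask that is asked about, followed so far |  |
| flask | 0.10 M | 0.800 equiv | 11 mol% |  | 2.5 d |

south-east run (percent of the substrate charged)

| time / h | product / % | substrate / % |
|---|---|---|
| 8.00 | 43.5 | 55.2 |
| 20.0 | 68.4 | 31.2 |
| 40.0 | 79.4 | 20.9 |
| 60.0 | 78.1 | 18.6 |

(each reading ± 1 percentage point)

- birch: change nothing and wait 2.5 d more
- alder: at 2.5 d add substrate, 50.0% of the amount charged, then wait 2.5 d
- maple: at 2.5 d take out 90% of the product then present, then wait 2.5 d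
- larch: at 2.5 d add partner, 100% of the amount charged, then wait 2.5 d

- what is taken out of product is counted as made
- the numbers in the tables scatter with a standard deviation of 1 percentage point
- additions bring no volume worth counting

- product, in percent of the substrate first charged, at 2.5 d
- the remedy with the largest gain of product, or "none" below 2 percentage points (birch / alder / maple / larch / none)
- product present, with what was taken out counted in, in percent of the substrate first charged, after birch
- product present, with what was taken out counted in, in percent of the substrate first charged, after maple

On the first rung I put whatever species carry the reaction. Product plus substrate averaged 98.8%, so I counted them as holding no readable share.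

The next rung is the partner. The last two product readings averaged 78.8%, close to the 0.80 equiv charged. I therefore took one partner per product, with partner as the limiting reagent and a ceiling of 80.0%.

Then I replaced the bending curve by one mean. The reading at 8.00 h gave 10.2 h, and the reading at 20.0 h gave 10.4 h. I kept 10.3 h as the partner lifetime, the time in which c(partner) falls by a factor e. At 40.0 h it gave 78.4% against the 79.4% read, a miss of 1 percentage point, about the scatter.

The last rung is the wait. The time 2.5 d spans 5.83 lifetimes, so I put the gap below the ceiling at 0.23 points, and I reckoned 79.8% now. Birch could gain that gap, less than the mark of 2 points. Alder and maple bring no partner, so I gave them the same gap, and I put both birch and maple at the ceiling. Larch brings more partner than the substrate last read, so I expected a gain near 18.6 points.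

The forecast gave 79.3% now, 80% after birch, 80% after maple and larch as the remedy, “so partner exhaustion is the simplest reading”.

The flask gave 79.8% now, 80.0% after birch and 80.0% after maple. The best remedy was larch, gaining 19 points, while birch, alder and maple gained 0.21 points each.

    initiator → 2 initiating radical (k = 6.40 × 10⁻⁴ /h)
    2 first chain carrier → ended chains (k = 4.30 × 10⁸ /M/s)
    substrate + second chain carrier → by-product + first chain carrier (k = 35000 /M/s)
    substrate + initiating radical → capped initiator + first chain carrier (k = 9.40 × 10⁵ /M/s)
    partner + first chain carrier → product + second chain carrier (k = 13000 /M/s)

The lifetime gave 0.291% of the partner left at 2.5 d, and this flask held 0.27%. I used the same reckoning on the neighbour flask charged with 0.200 equiv of partner. I put its ceiling at 20.0%, and with the same lifetime I reckoned 19.9% of product. That neighbour flask gave 19.9% of product, with 0.27% of its partner left and 79% of its substrate unreacted.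

Readings and results are simulated with made-up constants; scatter was added.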